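The oxocane is cut between C6 and C7, neighbouring ring carbons that both bear oxygen (C6 the ring ether oxygen, C7 an acetoxy group). Opened up, C7 is an aldehyde carbon and C6 the β-carbon of an (E)-β-alkoxyacrylate attached to O12; both are acceptor carbons, so samarium diiodide is used to turn C7 into a nucleophilic ketyl that attacks C6. This single operation closes the eight-membered ether, creates the C6 and C7 stereocentres and leaves C4 as an ester for the Z-enyne. The precursor is an acyclic C7 aldehyde with a sugar-derived cis 9,10-acetonide as hinge and a silyl ether at C13; C7 forms trans and is inverted later.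

Key step: step 13

Remark: atoms are numbered C1 (alkyne CH) to C15 (ethyl CH3), with the ring oxygen between C6 and C12 (target 6R,7R,9R,10S,12R,13S); the ring closure is assumed to give the 6,7-trans alcohol as it does for smaller rings, so C7 is inverted in step 18.

Step 1
Reactants: 1 2-deoxy-D-ribose; 2 2-methoxypropene
Product: 3 2-deoxy-3,4-O-isopropylidene-D-erythro-pentopyranose (lactol, anomer mixture)
Conditions: pyridinium p-toluenesulfonate (cat.), EtOAc, rt
Reagents that add atoms: none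
Why: Acid-catalysed acetalisation with an enol ether under kinetic control, in which only the cis 3,4-diol of the pyranose can close an unstrained dioxolane, so the lactol stays free and no stereocentre is touched.

Step 2
Reactants: 3 lactol acetonide
Product: 4 [(4R,5S)-2,2-dimethyl-5-(3-methylbut-2-en-1-yl)-1,3-dioxolan-4-yl]methanol
Conditions: i-PrPPh3I, n-BuLi, THF, 0 °C to rt
Reagents that add atoms: isopropyltriphenylphosphonium iodide, CC(C)[P+](c1ccccc1)(c1ccccc1)c1ccccc1.[I-]
Why: Wittig olefination of the lactol through its open hydroxy-aldehyde form, which masks C12 as a trisubstituted alkene (inert to the later hydroboration) and frees the C8 hydroxyl.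

Step 3
Reactants: 4 alkenol
Product: 5 (4S,5S)-2,2-dimethyl-5-(3-methylbut-2-en-1-yl)-1,3-dioxolane-4-carbaldehyde
Conditions: Dess–Martin periodinane, NaHCO3, CH2Cl2, 0 °C to rt; used crude
Reagents that add atoms: none
Why: Dess–Martin oxidation under buffered, non-basic conditions, which should keep the α-alkoxy centre C9 of the cis-dioxolane from epimerising.

Step 4
Reactants: 5 aldehyde
Product: 6 (4R,5S)-4-ethenyl-2,2-dimethyl-5-(3-methylbut-2-en-1-yl)-1,3-dioxolane
Conditions: Ph3PCH3Br, KN(SiMe3)2, THF, −78 to 0 °C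
Reagents that add atoms: methyltriphenylphosphonium bromide, C[P+](c1ccccc1)(c1ccccc1)c1ccccc1.[Br-]
Why: Wittig methylenation brings in C7, the non-stabilised ylide adding to the aldehyde at low temperature faster than C9 can epimerise.

Step 5
Reactants: 6 diene
Product: 8 2-[(4R,5S)-2,2-dimethyl-5-(3-methylbut-2-en-1-yl)-1,3-dioxolan-4-yl]ethanol, via B-alkyl-9-borabicyclononane 7 (not isolated)
Conditions: 9-BBN, THF, 0 °C to rt; then NaOH, H2O2, 0 °C
Reagents that add atoms: hydrogen peroxide, OO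
Why: Hydroboration–oxidation, in which the bulky borane adds to the monosubstituted alkene far faster than to the trisubstituted one and places boron on the terminal carbon C7.

Step 6
Reactants: 8 primary alcohol
Product: 9 triethylsilyl ether of 8
Conditions: Et3SiCl, imidazole, CH2Cl2, 0 °C
Reagents that add atoms: chlorotriethylsilane, CC[Si](Cl)(CC)CC
Why: Silylation of the primary alcohol gives an ether that survives ozonolysis, allylboration and hydrogenation and can later be oxidised directly to the aldehyde.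

Step 7
Reactants: 9 silyl ether
Product: 11 2-[(4S,5R)-2,2-dimethyl-5-(2-triethylsilyloxyethyl)-1,3-dioxolan-4-yl]acetaldehyde, via ozonide 10 (not isolated)
Conditions: O3, CH2Cl2, −78 °C; then PPh3, −78 °C to rt
Reagents that add atoms: ozone, [O-][O+]=O
Why: Ozonolysis with reductive work-up cleaves the electron-rich trisubstituted alkene to the free C12 aldehyde while silyl ether and acetonide are inert.

Step 8
Reactants: 12 (E)-3-(tert-butyldimethylsilyloxy)prop-1-enylboronic acid pinacol ester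
Product: 13 (E)-3-(tert-butyldimethylsilyloxy)prop-2-enylboronic acid pinacol ester
Conditions: [Ir(cod)(PMePh2)2]PF6 (2 mol%, activated with H2), THF, rt
Reagents that add atoms: none
Why: Iridium hydride-catalysed alkene isomerisation moves the double bond from boron to oxygen conjugation and should give the (E)-enol ether, the geometry that an anti adduct requires.

Step 9
Reactants: 11 aldehyde; 13 (E)-γ-silyloxyallylboronate
Product: 15 (2R,3S)-3-(tert-butyldimethylsilyloxy)-1-[(4S,5R)-2,2-dimethyl-5-(2-triethylsilyloxyethyl)-1,3-dioxolan-4-yl]pent-4-en-2-ol, via pinacol borate ester 14 (not isolated)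
Conditions: (S)-TRIP [(S)-3,3′-bis(2,4,6-triisopropylphenyl)-1,1′-binaphthyl-2,2′-diyl hydrogen phosphate] (5 mol%), 4 Å MS, toluene, −30 °C; aq. NaHCO3
Reagents that add atoms: none
Why: Chiral phosphoric acid-catalysed allylboration through a closed chair transition state, in which the equatorial (E)-γ-silyloxy group fixes the 12,13-anti relation and the catalyst (the (S)-enantiomer is expected to direct attack to the Si face of the aldehyde) sets C12 as R and thereby C13 as S.

Step 10
Reactants: 15 homoallylic alcohol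
Product: 16 (2R,3S)-3-(tert-butyldimethylsilyloxy)-1-[(4S,5R)-2,2-dimethyl-5-(2-triethylsilyloxyethyl)-1,3-dioxolan-4-yl]pentan-2-ol
Conditions: H2 (1 atm), Pd/C, EtOAc, rt
Reagents that add atoms: none
Why: Heterogeneous catalytic hydrogenation of the only alkene turns the vinyl group into the C14–C15 ethyl group without touching silyl ethers or acetonide.

Step 11
Reactants: 16 alcohol; 17 ethyl propiolate
Product: 18 ethyl (E)-3-{[(2R,3S)-3-(tert-butyldimethylsilyloxy)-1-[(4S,5R)-2,2-dimethyl-5-(2-triethylsilyloxyethyl)-1,3-dioxolan-4-yl]pentan-2-yl]oxy}prop-2-enoate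
Conditions: N-methylmorpholine, CH2Cl2, rt
Reagents that add atoms: none
Why: Amine-promoted oxa-Michael addition of the C12 hydroxyl to the ynoate should give the (E)-β-alkoxyacrylate, and the weak base does not shift the neighbouring silyl group.

Step 12
Reactants: 18 acrylate
Product: 20 ethyl (E)-3-{[(2R,3S)-3-(tert-butyldimethylsilyloxy)-1-[(4S,5R)-2,2-dimethyl-5-(2-oxoethyl)-1,3-dioxolan-4-yl]pentan-2-yl]oxy}prop-2-enoate, via alkoxysulfonium chloride 19 (not isolated)
Conditions: (COCl)2, DMSO, CH2Cl2, −78 to −40 °C; then Et3N, −78 to 0 °C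
Reagents that add atoms: none
Why: Swern oxidation applied directly to the primary triethylsilyl ether, which the chlorosulfonium ion cleaves selectively before base collapses the alkoxysulfonium ion to the C7 aldehyde, leaving secondary silyl ether, acetonide and acrylate alone.

Step 13
Reactants: 20 aldehyde acrylate
Product: 21 ethyl 2-[(6R,7S,9R,10S,12R)-12-[(1S)-1-(tert-butyldimethylsilyloxy)propyl]-7-hydroxy-9,10-(isopropylidenedioxy)oxocan-6-yl]acetate
Conditions: SmI2 (3 equiv, 0.1 M in THF), MeOH (4 equiv), THF (5 mM), 0 °C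
Reagents that add atoms: none
Why: Single-electron transfer from divalent samarium to the aldehyde gives a ketyl bound to trivalent samarium; this C7-centred radical is nucleophilic and attacks C6, the electron-poor β-carbon of the acrylate, and the α-ester radical so formed takes up a second electron and is protonated by methanol. The closest known reaction type is the samarium diiodide ketyl–β-alkoxyacrylate reductive cyclisation that is established for tetrahydropyrans and oxepanes; here the oxocane is closed in the 8-exo-trig mode (C6 inside the ring, C5 outside). C6 is controlled by the existing centre C12: in the folded chain the C12 side chain and the acrylate arm both lie pseudo-equatorial, which should put H6 and H12 on the same face (6,12-cis). C7 is controlled by chelation of the samarium-bound ketyl oxygen to the ester carbonyl across the (E)-alkene, which should place the new hydroxyl anti to the C6 acetate arm (6,7-trans). The step needs only the 6,12-cis relation, since C7 is corrected in step 18; it is secured by the (E)-acrylate geometry and by the cis-fused dioxolane, which forces C8 and C11 onto the same side, bends the chain and should let ring closure outrun simple reduction of the ketyl.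

Step 14
Reactants: 21 hydroxy ester
Product: 22 C7 triethylsilyl ether of 21
Conditions: Et3SiOTf, 2,6-lutidine, CH2Cl2, −78 °C
Reagents that add atoms: triethylsilyl trifluoromethanesulfonate, CC[Si](CC)(CC)OS(=O)(=O)C(F)(F)F
Why: Silylation with a silyl triflate caps the hindered C7 hydroxyl so that the next step gives a true aldehyde and not a lactol, and the new ether is more labile than the C13 TBS ether.

Step 15
Reactants: 22 silylated ester
Product: 23 2-[(6R,7S,9R,10S,12R)-12-[(1S)-1-(tert-butyldimethylsilyloxy)propyl]-9,10-(isopropylidenedioxy)-7-(triethylsilyloxy)oxocan-6-yl]acetaldehyde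
Conditions: i-Bu2AlH (1.1 equiv), CH2Cl2, −78 °C; aq. potassium sodium tartrate
Reagents that add atoms: none
Why: Partial ester reduction with the aluminium hydride at low temperature stops at the aluminium hemiacetal, which releases the C4 aldehyde on work-up.

Step 16
Reactants: 23 aldehyde; 24 1,3-bis(triisopropylsilyl)propyne
Product: 26 (Z)-enyne with C1 triisopropylsilyl group (C7 OSiEt3 and C13 OTBS kept), via β-silyl lithium alkoxide 25 (not isolated)
Conditions: 24, n-BuLi, THF, −78 °C; then 23, −78 to 0 °C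
Reagents that add atoms: none
Why: Peterson olefination with the lithiated bis-silyl propyne, whose bulky silyl groups should favour the adduct that loses lithium silanolate by syn-elimination to the (Z)-C3=C4 enyne.

Step 17
Reactants: 26 silylated enyne
Product: 27 (6R,7S)-C7 alcohol (C13 OTBS and C1 silyl group kept)
Conditions: HF·pyridine, pyridine, THF, 0 °C
Reagents that add atoms: none
Why: Buffered fluoride desilylation removes the secondary triethylsilyl ether much faster than the more hindered TBS ether or the C-silyl alkyne, and the acetonide is stable.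

Step 18
Reactants: 27 C7 alcohol
Product: 28 (6R,7R)-C7 4-nitrobenzoate
Conditions: 4-O2NC6H4CO2H, PPh3, diisopropyl azodicarboxylate, toluene, 0 °C to rt
Reagents that add atoms: 4-nitrobenzoic acid, OC(=O)c1ccc(cc1)[N+](=O)[O-]
Why: Mitsunobu reaction, in which the carboxylate displaces the alkoxyphosphonium group at C7 by SN2 with inversion and so turns the 6,7-trans into the 6,7-cis arrangement of the target (C7 R).

Step 19
Reactants: 28 nitrobenzoate
Product: 29 (6R,7R)-C7 alcohol
Conditions: K2CO3, MeOH, 0 °C to rt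
Reagents that add atoms: none
Why: Base-catalysed methanolysis (transesterification) removes the electron-poor aryl ester without touching silyl groups, acetonide or enyne.

Step 20
Reactants: 29 alcohol
Product: 30 7,13-diol with terminal alkyne (9,10-acetonide kept)
Conditions: Bu4NF, THF, 0 °C to rt
Reagents that add atoms: none
Why: Fluoride-mediated desilylation cleaves both the O–Si bond at C13 and the C–Si bond at C1.

Step 21
Reactants: 30 diol
Product: 31 7,13-diacetate 9,10-acetonide
Conditions: Ac2O, pyridine, 4-dimethylaminopyridine (cat.), CH2Cl2, rt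
Reagents that add atoms: acetic anhydride, CC(=O)OC(C)=O
Why: Nucleophile-catalysed acylation esterifies both secondary alcohols while the 9,10-diol is still masked.

Step 22
Reactants: 31 diacetate acetonide
Product: 32 CNP0314743.1
Conditions: CF3CO2H/H2O (9:1), 0 °C
Reagents that add atoms: none
Why: Acid-catalysed acetal hydrolysis frees the 9,10-diol, and the acetates and the enyne should tolerate brief cold aqueous acid.

Compound list
1 | 2-deoxy-D-ribose, (3S,4R)-3,4,5-trihydroxypentanal | O=CC[C@H](O)[C@H](O)CO | starting material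
2 | 2-methoxypropene | COC(C)=C | starting material
3 | 2-deoxy-3,4-O-isopropylidene-D-erythro-pentopyranose (lactol, anomer mixture) | OC1C[C@@H]2OC(C)(C)O[C@@H]2CO1 | intermediate
4 | [(4R,5S)-2,2-dimethyl-5-(3-methylbut-2-en-1-yl)-1,3-dioxolan-4-yl]methanol | OC[C@H]1OC(C)(C)O[C@H]1CC=C(C)C | intermediate
5 | (4S,5S)-2,2-dimethyl-5-(3-methylbut-2-en-1-yl)-1,3-dioxolane-4-carbaldehyde | O=C[C@H]1OC(C)(C)O[C@H]1CC=C(C)C | intermediate
6 | (4R,5S)-4-ethenyl-2,2-dimethyl-5-(3-methylbut-2-en-1-yl)-1,3-dioxolane | C=C[C@H]1OC(C)(C)O[C@H]1CC=C(C)C | intermediate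
7 | 9-{2-[(4R,5S)-2,2-dimethyl-5-(3-methylbut-2-en-1-yl)-1,3-dioxolan-4-yl]ethyl}-9-borabicyclo[3.3.1]nonane | C(C[C@H]1OC(C)(C)O[C@H]1CC=C(C)C)B1C2CCCC1CCC2 | intermediate
8 | 2-[(4R,5S)-2,2-dimethyl-5-(3-methylbut-2-en-1-yl)-1,3-dioxolan-4-yl]ethanol | OCC[C@H]1OC(C)(C)O[C@H]1CC=C(C)C | intermediate
9 | triethyl{2-[(4R,5S)-2,2-dimethyl-5-(3-methylbut-2-en-1-yl)-1,3-dioxolan-4-yl]ethoxy}silane | CC[Si](CC)(CC)OCC[C@H]1OC(C)(C)O[C@H]1CC=C(C)C | intermediate
10 | 3,3-dimethyl-5-{[(4S,5R)-2,2-dimethyl-5-(2-triethylsilyloxyethyl)-1,3-dioxolan-4-yl]methyl}-1,2,4-trioxolane (ozonide) | CC[Si](CC)(CC)OCC[C@H]1OC(C)(C)O[C@H]1CC2OOC(C)(C)O2 | intermediate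
11 | 2-[(4S,5R)-2,2-dimethyl-5-(2-triethylsilyloxyethyl)-1,3-dioxolan-4-yl]acetaldehyde | CC[Si](CC)(CC)OCC[C@H]1OC(C)(C)O[C@H]1CC=O | intermediate
12 | (E)-3-(tert-butyldimethylsilyloxy)prop-1-enylboronic acid pinacol ester | CC(C)(C)[Si](C)(C)OC/C=C/B1OC(C)(C)C(C)(C)O1 | starting material
13 | (E)-3-(tert-butyldimethylsilyloxy)prop-2-enylboronic acid pinacol ester | CC(C)(C)[Si](C)(C)O/C=C/CB1OC(C)(C)C(C)(C)O1 | intermediate
14 | pinacol borate ester of 15 at the C12 oxygen | CC[Si](CC)(CC)OCC[C@H]1OC(C)(C)O[C@H]1C[C@@H](OB2OC(C)(C)C(C)(C)O2)[C@H](C=C)O[Si](C)(C)C(C)(C)C | intermediate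
15 | (2R,3S)-3-(tert-butyldimethylsilyloxy)-1-[(4S,5R)-2,2-dimethyl-5-(2-triethylsilyloxyethyl)-1,3-dioxolan-4-yl]pent-4-en-2-ol | CC[Si](CC)(CC)OCC[C@H]1OC(C)(C)O[C@H]1C[C@@H](O)[C@H](C=C)O[Si](C)(C)C(C)(C)C | intermediate
16 | (2R,3S)-3-(tert-butyldimethylsilyloxy)-1-[(4S,5R)-2,2-dimethyl-5-(2-triethylsilyloxyethyl)-1,3-dioxolan-4-yl]pentan-2-ol | CC[Si](CC)(CC)OCC[C@H]1OC(C)(C)O[C@H]1C[C@@H](O)[C@H](CC)O[Si](C)(C)C(C)(C)C | intermediate
17 | ethyl propiolate | C#CC(=O)OCC | starting material
18 | ethyl (E)-3-{[(2R,3S)-3-(tert-butyldimethylsilyloxy)-1-[(4S,5R)-2,2-dimethyl-5-(2-triethylsilyloxyethyl)-1,3-dioxolan-4-yl]pentan-2-yl]oxy}prop-2-enoate | CC[Si](CC)(CC)OCC[C@H]1OC(C)(C)O[C@H]1C[C@@H](O/C=C/C(=O)OCC)[C@H](CC)O[Si](C)(C)C(C)(C)C | intermediate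
19 | dimethyl(alkoxy)sulfonium chloride of the C7 oxygen of 18 | C[S+](C)OCC[C@H]1OC(C)(C)O[C@H]1C[C@@H](O/C=C/C(=O)OCC)[C@H](CC)O[Si](C)(C)C(C)(C)C.[Cl-] | intermediate
20 | ethyl (E)-3-{[(2R,3S)-3-(tert-butyldimethylsilyloxy)-1-[(4S,5R)-2,2-dimethyl-5-(2-oxoethyl)-1,3-dioxolan-4-yl]pentan-2-yl]oxy}prop-2-enoate (key-step precursor) | O=CC[C@H]1OC(C)(C)O[C@H]1C[C@@H](O/C=C/C(=O)OCC)[C@H](CC)O[Si](C)(C)C(C)(C)C | intermediate
21 | ethyl 2-[(6R,7S,9R,10S,12R)-12-[(1S)-1-(tert-butyldimethylsilyloxy)propyl]-7-hydroxy-9,10-(isopropylidenedioxy)oxocan-6-yl]acetate (6,12-cis, 6,7-trans) | CCOC(=O)C[C@H]1O[C@@H]([C@H](CC)O[Si](C)(C)C(C)(C)C)C[C@@H]2OC(C)(C)O[C@@H]2C[C@@H]1O | intermediate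
22 | C7 triethylsilyl ether of 21 | CCOC(=O)C[C@H]1O[C@@H]([C@H](CC)O[Si](C)(C)C(C)(C)C)C[C@@H]2OC(C)(C)O[C@@H]2C[C@@H]1O[Si](CC)(CC)CC | intermediate
23 | C4 aldehyde: 2-[(6R,7S,9R,10S,12R)-12-[(1S)-1-(tert-butyldimethylsilyloxy)propyl]-9,10-(isopropylidenedioxy)-7-(triethylsilyloxy)oxocan-6-yl]acetaldehyde | O=CC[C@H]1O[C@@H]([C@H](CC)O[Si](C)(C)C(C)(C)C)C[C@@H]2OC(C)(C)O[C@@H]2C[C@@H]1O[Si](CC)(CC)CC | intermediate
24 | 1,3-bis(triisopropylsilyl)propyne | CC(C)[Si](C(C)C)(C(C)C)CC#C[Si](C(C)C)(C(C)C)C(C)C | starting material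
25 | lithium alkoxide of the C4 carbinol carrying C3 and C1 triisopropylsilyl groups (Peterson adduct, C3/C4 mixture) | CC(C)[Si](C(C)C)(C(C)C)C#CC([Si](C(C)C)(C(C)C)C(C)C)C(O[Li])C[C@H]1O[C@@H]([C@H](CC)O[Si](C)(C)C(C)(C)C)C[C@@H]2OC(C)(C)O[C@@H]2C[C@@H]1O[Si](CC)(CC)CC | intermediate
26 | (3Z)-enyne, C1 triisopropylsilyl, (6R,7S)-7-triethylsilyloxy, 13-OTBS, 9,10-acetonide | CC(C)[Si](C(C)C)(C(C)C)C#C/C=C\C[C@H]1O[C@@H]([C@H](CC)O[Si](C)(C)C(C)(C)C)C[C@@H]2OC(C)(C)O[C@@H]2C[C@@H]1O[Si](CC)(CC)CC | intermediate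
27 | (3Z)-enyne, C1 triisopropylsilyl, (6R,7S)-7-hydroxy, 13-OTBS, 9,10-acetonide | CC(C)[Si](C(C)C)(C(C)C)C#C/C=C\C[C@H]1O[C@@H]([C@H](CC)O[Si](C)(C)C(C)(C)C)C[C@@H]2OC(C)(C)O[C@@H]2C[C@@H]1O | intermediate
28 | (6R,7R)-7-(4-nitrobenzoyloxy) analogue of 27 (C7 inverted) | CC(C)[Si](C(C)C)(C(C)C)C#C/C=C\C[C@H]1O[C@@H]([C@H](CC)O[Si](C)(C)C(C)(C)C)C[C@@H]2OC(C)(C)O[C@@H]2C[C@H]1OC(=O)c3ccc(cc3)[N+](=O)[O-] | intermediate
29 | (6R,7R)-7-hydroxy analogue (6,7-cis), C1 triisopropylsilyl, 13-OTBS, 9,10-acetonide | CC(C)[Si](C(C)C)(C(C)C)C#C/C=C\C[C@H]1O[C@@H]([C@H](CC)O[Si](C)(C)C(C)(C)C)C[C@@H]2OC(C)(C)O[C@@H]2C[C@H]1O | intermediate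
30 | (3Z,6R,7R,9R,10S,12R,13S)-7,13-dihydroxy-9,10-(isopropylidenedioxy)-6,12-epoxypentadec-3-en-1-yne | C#C/C=C\C[C@H]1O[C@@H]([C@H](CC)O)C[C@@H]2OC(C)(C)O[C@@H]2C[C@H]1O | intermediate
31 | 7,13-diacetate of 30 | C#C/C=C\C[C@H]1O[C@@H]([C@H](CC)OC(C)=O)C[C@@H]2OC(C)(C)O[C@@H]2C[C@H]1OC(C)=O | intermediate
32 | CNP0314743.1, (3Z,6R,7R,9R,10S,12R,13S)-7,13-diacetoxy-9,10-dihydroxy-6,12-epoxypentadec-3-en-1-yne | C#C/C=C\C[C@H]1O[C@@H]([C@H](CC)OC(C)=O)C[C@H](O)[C@H](O)C[C@H]1OC(C)=O | target

Total step count: 22. Longest linear sequence: 21 steps (steps 1–7 and 9–22, from 2-deoxy-D-ribose); step 8 is a one-step side branch that prepares the allylboron reagent.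

Steps most likely to fail

Step 13. Reduction of the ketyl to the alkoxide, or pinacol coupling, may outrun the slow eight-membered closure, and control at C6 may be weak. The fallback closes the same C6–C7 bond by ring-closing metathesis of an enol ether and sets both centres by hydroboration; it sets out from alcohol 16 and comes back at aldehyde 23. Alcohol 16 is esterified with 3-(4-methoxybenzyloxy)propanoic acid (dicyclohexylcarbodiimide, 4-dimethylaminopyridine) to the C12 ester F1. Direct Swern oxidation of its primary triethylsilyl ether gives the aldehyde ester F2. The Tebbe reagent Cp2Ti(μ-Cl)(μ-CH2)AlMe2 methylenates both the aldehyde and the ester carbonyl to the enol ether diene F3. The second-generation Grubbs catalyst RuCl2(=CHPh)(PCy3)(SIMes) joins C6 and C7 in the cyclic enol ether F4. Hydroboration with BH3·THF and oxidation (NaOH, H2O2) put H on C6 and OH on C7 from the same face to give the 6,7-trans alcohol F5; the face of attack at C6 would have to be confirmed. Et3SiOTf gives the silyl ether F6, DDQ frees the primary alcohol F7, and Dess–Martin oxidation gives 23.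

Step 18. The activated alcohol may eliminate to a ring alkene, or the hindered alkoxyphosphonium ion may fail to undergo substitution. The fallback replaces substitution by oxidation and reduction; it sets out from alcohol 27 and comes back at alcohol 29, so steps 18 and 19 are both replaced. Dess–Martin oxidation gives the C7 ketone F8. LiBH(s-Bu)3 (THF, −78 °C) should deliver hydride to the face away from the C6 side chain and give the 6,7-cis alcohol 29.

Step 9. The β-stereocentre or the bulky γ-silyloxy group may erode catalyst control of the aldehyde face, and the enol ether reagent may be slow or acid-sensitive. The fallback moves the chiral controller onto boron as a stoichiometric auxiliary; it sets out from boronate 12 (with aldehyde 11) and comes back at alcohol 15. NaIO4 and NH4OAc in aqueous acetone cleave the pinacol ester to the boronic acid F9. Esterification with diisopropyl L-tartrate (MgSO4) gives the tartrate alkenylboronate F10. The iridium-catalysed isomerisation of step 8 gives the tartrate (E)-γ-silyloxyallylboronate F11. Uncatalysed addition to 11 (toluene, 4 Å MS, −78 °C), in which the (R,R)-tartrate is expected to direct attack to the Si face, gives 15.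

Further compounds
F1 | step 13 | (2R,3S)-3-(tert-butyldimethylsilyloxy)-1-[(4S,5R)-2,2-dimethyl-5-(2-triethylsilyloxyethyl)-1,3-dioxolan-4-yl]pentan-2-yl 3-(4-methoxybenzyloxy)propanoate | CC[Si](CC)(CC)OCC[C@H]1OC(C)(C)O[C@H]1C[C@@H](OC(=O)CCOCc2ccc(OC)cc2)[C@H](CC)O[Si](C)(C)C(C)(C)C
F2 | step 13 | C7 aldehyde of F1 | O=CC[C@H]1OC(C)(C)O[C@H]1C[C@@H](OC(=O)CCOCc2ccc(OC)cc2)[C@H](CC)O[Si](C)(C)C(C)(C)C
F3 | step 13 | enol ether diene (C7 terminal alkene, C6 1-alkoxyvinyl group on O12) | C=CC[C@H]1OC(C)(C)O[C@H]1C[C@@H](OC(=C)CCOCc2ccc(OC)cc2)[C@H](CC)O[Si](C)(C)C(C)(C)C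
F4 | step 13 | cyclic enol ether (C6=C7 oxocene) with 2-(4-methoxybenzyloxy)ethyl group on C6 | COc1ccc(COCCC2=CC[C@H]3OC(C)(C)O[C@H]3C[C@@H](O2)[C@H](CC)O[Si](C)(C)C(C)(C)C)cc1
F5 | step 13 | (6R,7S)-7-hydroxy oxocane with 2-(4-methoxybenzyloxy)ethyl group on C6 | COc1ccc(COCC[C@H]2O[C@@H]([C@H](CC)O[Si](C)(C)C(C)(C)C)C[C@@H]3OC(C)(C)O[C@@H]3C[C@@H]2O)cc1
F6 | step 13 | C7 triethylsilyl ether of F5 | COc1ccc(COCC[C@H]2O[C@@H]([C@H](CC)O[Si](C)(C)C(C)(C)C)C[C@@H]3OC(C)(C)O[C@@H]3C[C@@H]2O[Si](CC)(CC)CC)cc1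
F7 | step 13 | C4 primary alcohol (2-hydroxyethyl group on C6, C7 OSiEt3) | OCC[C@H]1O[C@@H]([C@H](CC)O[Si](C)(C)C(C)(C)C)C[C@@H]2OC(C)(C)O[C@@H]2C[C@@H]1O[Si](CC)(CC)CC
F8 | step 18 | C7 ketone of the silylated enyne | CC(C)[Si](C(C)C)(C(C)C)C#C/C=C\C[C@H]1O[C@@H]([C@H](CC)O[Si](C)(C)C(C)(C)C)C[C@@H]2OC(C)(C)O[C@@H]2CC1=O
F9 | step 9 | (E)-3-(tert-butyldimethylsilyloxy)prop-1-enylboronic acid | CC(C)(C)[Si](C)(C)OC/C=C/B(O)O
F10 | step 9 | diisopropyl (4R,5R)-2-[(E)-3-(tert-butyldimethylsilyloxy)prop-1-enyl]-1,3,2-dioxaborolane-4,5-dicarboxylate | CC(C)OC(=O)[C@@H]1OB(/C=C/CO[Si](C)(C)C(C)(C)C)O[C@H]1C(=O)OC(C)C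
F11 | step 9 | diisopropyl (4R,5R)-2-[(E)-3-(tert-butyldimethylsilyloxy)prop-2-enyl]-1,3,2-dioxaborolane-4,5-dicarboxylate | CC(C)OC(=O)[C@@H]1OB(C/C=C/O[Si](C)(C)C(C)(C)C)O[C@H]1C(=O)OC(C)C
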